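The amount of target in the noon flask stands still: from 15.0 min to 80.0 min the target readings lie around 38.2%, within their scatter of 1 percentage point.

| flask | starting material | reagent | temperature | remark | time |
|---|---|---|---|---|---|
| noon | 0.80 M | 0.76 M | 25 °C | the very flask that is asked about, followed so far |  |
| dawn | 0.80 M | 1.5 M | 20 °C | run made earlier |  |
| flask | 0.80 M | 0.760 M | 25 °C |  | 2.0 h |

- noon (time / min: target / %): 15.0: 38.2; 30.0: 37.3; 40.0: 39.4; 60.0: 38.5; 80.0: 37.6
- dawn (time / min: target / %): 2.00: 9.9; 4.00: 17.2; 6.00: 22.8; 8.00: 23.6; 10.0: 25.2

(each reading ± 1 percentage point)

* target, in percent of the starting material first charged, at 2.0 h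
* what to do for the largest gain in target; "none" if nothing gains more than 2 percentage points (elm / ash / cedar / larch / none)
* target present, with what was taken out counted in, in percent of the starting material first charged, after ash
* target present, with what was taken out counted in, in percent of the starting material first charged, after cedar

- elm: at 2.0 h add reagent, 50.0% of the amount charged, then wait 4.0 h
- ash: at 2.0 h take out 90% of the target then present, then wait 4.0 h
- cedar: at 2.0 h raise the temperature by 25 K, then wait 4.0 h
- larch: change nothing and wait 4.0 h more

- target that was removed still counts
- additions bring no volume worth counting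

Two amounts count in the noon flask, the target on the plateau and the rest of the charge. Their ratio, target over rest, is 0.618, called here the split. The plateau stands by 15.0 min, well before 2.0 h, so the flask at 2.0 h should read 38.2%. This is read as thermodynamic control, with the split held by a balance and not by a clock.

If so, ash lifts out 34.4% of the charge, and the remaining pool returns to the same split within the wait of 4.0 h. That gives 59.4%, counting what was removed. Larch gains nothing. Elm stays unreckoned here: the dawn flask differs from the noon flask in reagent and temperature together, and its readings still climb at 10.0 min, so it shows no effect of reagent by itself. Cedar beats ash once the heated split passes 1.47. The dawn flask shows no plateau, so this reckoning gives the threshold and not the heated amount.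

The forecast gives 38.2% now, 59.5% after ash, 75% after cedar and cedar as best, reading the balance as “independent of reagent level and endothermic”. Its ash figure differs from the one above in the last digit.

The flask gives 38.2%, then 59.4% after ash and 72.8% after cedar, and cedar gains 35 points against 21 points for ash, under this scheme:

    intermediate A → intermediate B (k = 0.0380 s⁻¹, Ea = 83.0 kJ mol⁻¹)
    starting material ⇌ intermediate A (K = 3.90, k = 0.0984 s⁻¹, Ea = 86.0 kJ mol⁻¹, ΔH = −65.0 kJ mol⁻¹)
    intermediate B → target (k = 0.00445 s⁻¹, Ea = 95.0 kJ mol⁻¹)
    target ⇌ isomer of the product (K = 1.62, k = 0.0154 s⁻¹, Ea = 85.0 kJ mol⁻¹, ΔH = −47.0 kJ mol⁻¹)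
    (constants at 25 °C)

The rest behind the split of 0.618 is isomer of the product, 61.8% of the charge at 120 min, and the run without that step gives 100% target. The neighbour flask at 50 °C shows the heated balance: its split of 2.68 stands above the threshold of 1.47, with target at 72.8%.

(The numbers in the tables stem from a simulated flask with made-up constants, noise included.)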